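**Plan**

- Retrosynthesis: the six benzyl ethers come off last. The C4 ketone is traced back to its carbinol, which locks the configuration. The O1–C2 and C4–C4a bonds of flavanone ring C are then cut together, giving the 2-iodo-3,5-bis(benzyloxy)phenyl ester of an α-aryl cinnamic acid. That acid is cut at the ester C–O bond, at the flavone pyranone ring (chalcone) and at the Cα–aryl bond (Suzuki).
- Forward order: α-bromocinnamate (Wittig), α-aryl cinnamate (borylation/Suzuki), flavone half (Claisen–Schmidt, then closure of its ring C with I2/DMSO), iodoaryl ester, ring C of the flavanone half (step 7), reduction/oxidation, debenzylation.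
- Enabling feature: in flavanone ring A the carbon C4a lies between C8a, which carries O1, and the oxygen-bearing C5 (phloroglucinol pattern). A carbanion at C4a of an O1-acylated phenol can therefore move the cinnamoyl carbon (C4) from O1 to C4a and free O1 to add to C2. The C3 aryl group is already the α-aryl group of the acid.
- Stereochemistry: step 7 should give the racemic 2,3-trans ketone under thermodynamic control. C2 and C3 are then set absolutely by Ru-catalysed transfer hydrogenation with dynamic kinetic resolution (step 8) and kept through base-free oxidation and neutral hydrogenolysis.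

Key step: step 7

Assumption: benzyl ethers 5, 8 and 12 are bought; each is otherwise one benzylation away from the parent phenol.

**Step 1**
Reactants: 1 4-(benzyloxy)benzaldehyde; 2 methyl (triphenylphosphoranylidene)acetate
Product: 4 methyl (Z)-2-bromo-3-[4-(benzyloxy)phenyl]prop-2-enoate, via bromo ylide 3 (not isolated)
Conditions: NBS, CH2Cl2, −20 °C; then 1, −20 °C → rt
Reagents that add atoms: N-bromosuccinimide (NBS), O=C1CCC(=O)N1Br
Why: One-pot ylide bromination and Wittig olefination, in which the stabilized bromo ylide should give the α-bromo acrylate with bromine and aryl group cis (Z).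

**Step 2**
Reactants: 5 4-(benzyloxy)-3-bromobenzaldehyde; 4 methyl (Z)-2-bromo-3-[4-(benzyloxy)phenyl]prop-2-enoate
Product: 7 methyl (E)-2-[2-(benzyloxy)-5-formylphenyl]-3-[4-(benzyloxy)phenyl]prop-2-enoate, via pinacol boronate 6 (not isolated)
Conditions: B2pin2, Pd(dppf)Cl2 (3 mol%), KOAc, 1,4-dioxane, 90 °C; then 4, aq. K3PO4, 80 °C
Reagents that add atoms: none
Why: Miyaura borylation followed in the same pot by Suzuki–Miyaura coupling, in which the alkenyl bromide couples with retention so that the two aryl groups end up cis, and aldehyde and ester tolerate acetate and phosphate.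

**Step 3**
Reactants: 7 methyl (E)-2-[2-(benzyloxy)-5-formylphenyl]-3-[4-(benzyloxy)phenyl]prop-2-enoate; 8 1-[2,4-bis(benzyloxy)-6-hydroxyphenyl]ethanone
Product: 10 (E)-2-{2-(benzyloxy)-5-[(E)-3-(2,4-bis(benzyloxy)-6-hydroxyphenyl)-3-oxoprop-1-enyl]phenyl}-3-[4-(benzyloxy)phenyl]prop-2-enoic acid, via chalcone methyl ester 9 (not isolated)
Conditions: KOH (aq. 50%), EtOH/THF, rt; then 60 °C; HCl work-up
Reagents that add atoms: potassium hydroxide, [K+].[OH-]
Why: Claisen–Schmidt aldol condensation of the acetophenone enolate with the non-enolizable aldehyde should give the (E)-chalcone, and the same hydroxide saponifies the methyl ester on warming.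

**Step 4**
Reactants: 10 chalcone acid
Product: 11 (E)-2-{2-(benzyloxy)-5-[5,7-bis(benzyloxy)-4-oxo-4H-chromen-2-yl]phenyl}-3-[4-(benzyloxy)phenyl]prop-2-enoic acid
Conditions: I2 (10 mol%), DMSO, 120 °C
Reagents that add atoms: none
Why: Iodine-catalysed oxidative cyclization of a 2'-hydroxychalcone in DMSO (oxa-Michael closure, α-iodination, loss of HI, DMSO reoxidizing iodide) is the standard flavone synthesis and should leave the benzyl ethers and the acrylic acid untouched.

**Step 5**
Reactants: 12 3,5-bis(benzyloxy)phenol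
Product: 13 3,5-bis(benzyloxy)-2-iodophenol
Conditions: NIS, CH2Cl2, −20 → 0 °C, dark
Reagents that add atoms: N-iodosuccinimide (NIS), O=C1CCC(=O)N1I
Why: Electrophilic aromatic iodination, in which the free hydroxyl is the strongest director and its ortho carbon is less crowded than the carbon between the two benzyloxy groups, so the 2-iodo isomer should predominate and the 4-iodo isomer is removed by chromatography.

**Step 6**
Reactants: 11 flavone acid; 13 3,5-bis(benzyloxy)-2-iodophenol
Product: 14 3,5-bis(benzyloxy)-2-iodophenyl (E)-2-{2-(benzyloxy)-5-[5,7-bis(benzyloxy)-4-oxo-4H-chromen-2-yl]phenyl}-3-[4-(benzyloxy)phenyl]prop-2-enoate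
Conditions: EDC·HCl, DMAP (1 equiv), CH2Cl2, rt
Reagents that add atoms: none
Why: Steglich esterification through the acylpyridinium, with a full equivalent of DMAP because acid and phenol are both hindered.

**Step 7**
Reactants: 14 iodoaryl ester
Product: 17 (2RS,3SR)-5,7-bis(benzyloxy)-2-[4-(benzyloxy)phenyl]-3-{2-(benzyloxy)-5-[5,7-bis(benzyloxy)-4-oxo-4H-chromen-2-yl]phenyl}-2,3-dihydro-4H-chromen-4-one (racemic 2,3-trans), via arylmagnesium chloride 15 (not isolated), via chloromagnesium chalcone phenoxide 16 (not isolated)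
Conditions: i-PrMgCl·LiCl (1.1 equiv), THF, −40 → 0 °C; then AcOH/NaOAc, EtOH, 50 °C
Reagents that add atoms: none
Why: Proposed new method: iodine–magnesium exchange places a carbanion on the ring carbon between the acyloxy oxygen and a benzyloxy group, this carbanion adds to its own ester carbonyl through a four-membered transition state (4-exo-trig), the tetrahedral intermediate collapses with O-to-C 1,3-acyl shift to the 2'-oxidochalcone 16, and the freed oxygen closes ring C by 6-endo-trig oxa-Michael addition to the β-carbon once the acetate buffer loosens the magnesium chelate. The closest known reaction types are the halogen–metal-exchange-initiated anionic ortho-Fries rearrangement of 2-haloaryl esters and the insertion of arynes into α,β-unsaturated carboxylic acids, which passes through the same 2-acyloxyaryl anion and ends in 4-chromanones; neither has been run as a magnesium-mediated cascade on an α-aryl cinnamate. C2 is formed in the reversible oxa-Michael step and C3 by protonation of the resulting enolate, and equilibration through the enol and the ring-opened chalcone should leave the diequatorial 2,3-trans isomer as a racemate, the absolute configuration being set in step 8. The step needs C-acylation/O-alkylation in place of the C-alkylation/O-acylation (4-aryl dihydrocoumarin) mode common for phenols and cinnamoyl electrophiles, and acylation ortho and not para to the oxygen: the ester bridge commits the cinnamoyl unit as an acyl donor on O1, the iodine fixes the attacking carbon, and the Z geometry of the aryl ester holds that carbon next to the carbonyl and away from the β-carbon. Exchange at −40 °C should outpace addition of the Grignard reagent to the flavone or enoate carbonyl, and if the arylmagnesium instead expelled carboxylate to an aryne, re-addition of the carboxylate at the carbon remote from the benzyloxy group would return the same anion.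

**Step 8**
Reactants: 17 racemic trans-flavanone
Product: 18 (2R,3R,4S)-5,7-bis(benzyloxy)-2-[4-(benzyloxy)phenyl]-3-{2-(benzyloxy)-5-[5,7-bis(benzyloxy)-4-oxo-4H-chromen-2-yl]phenyl}-3,4-dihydro-2H-chromen-4-ol (2,3-trans, 3,4-cis)
Conditions: RuCl[(S,S)-TsDPEN](p-cymene) (5 mol%), HCO2H/Et3N (2:5), DMF, 40 °C
Reagents that add atoms: none
Why: Noyori–Ikariya asymmetric transfer hydrogenation run as a dynamic kinetic resolution, a known reaction type for 2,3-disubstituted flavanones: in the amine-rich medium 17 should racemize by retro-oxa-Michael opening of O1–C2 and enolization at C3, while the (S,S) catalyst delivers hydride to the face that gives the 4S benzylic alcohol and, approaching anti to the adjacent C3 aryl group, should do so quickly only for the (2R,3S) ketone, so C2 and C3 are fixed here and locked in the non-epimerizable alcohol.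

**Step 9**
Reactants: 18 flavan-4-ol
Product: 19 (2R,3S)-5,7-bis(benzyloxy)-2-[4-(benzyloxy)phenyl]-3-{2-(benzyloxy)-5-[5,7-bis(benzyloxy)-4-oxo-4H-chromen-2-yl]phenyl}-2,3-dihydro-4H-chromen-4-one
Conditions: Dess–Martin periodinane, CH2Cl2, 0 °C → rt, no added base
Reagents that add atoms: none
Why: Dess–Martin oxidation of the benzylic alcohol without base should regenerate the ketone without opening ring C, so C2 stays R and C3, already the more stable trans epimer, keeps its geometry (now S).

**Step 10**
Reactants: 19 hexabenzyl ether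
Product: 20 (2R,3S)-5,7-dihydroxy-3-[2-hydroxy-5-(5,7-dihydroxy-4-oxo-4H-chromen-2-yl)phenyl]-2-(4-hydroxyphenyl)-2,3-dihydro-4H-chromen-4-one
Conditions: H2 (1 atm), 10% Pd/C, THF/MeOH, rt
Reagents that add atoms: none
Why: Catalytic hydrogenolysis of the six benzyl aryl ethers under neutral conditions should neither epimerize the flavanone (no base) nor dehydrate the 2-hydroxyaryl ketone to a benzofuran (no acid).

**Compound list**

1 | 4-(benzyloxy)benzaldehyde | O=Cc1ccc(OCc2ccccc2)cc1 | starting material
2 | methyl (triphenylphosphoranylidene)acetate | COC(=O)C=P(c1ccccc1)(c1ccccc1)c1ccccc1 | starting material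
3 | methyl bromo(triphenylphosphoranylidene)acetate | COC(=O)C(Br)=P(c1ccccc1)(c1ccccc1)c1ccccc1 | intermediate (not isolated)
4 | methyl (Z)-2-bromo-3-[4-(benzyloxy)phenyl]prop-2-enoate | COC(=O)/C(Br)=C/c1ccc(OCc2ccccc2)cc1 | intermediate
5 | 4-(benzyloxy)-3-bromobenzaldehyde | O=Cc1ccc(OCc2ccccc2)c(Br)c1 | starting material
6 | 4-(benzyloxy)-3-(4,4,5,5-tetramethyl-1,3,2-dioxaborolan-2-yl)benzaldehyde | O=Cc1ccc(OCc2ccccc2)c(B2OC(C)(C)C(C)(C)O2)c1 | intermediate (not isolated)
7 | methyl (E)-2-[2-(benzyloxy)-5-formylphenyl]-3-[4-(benzyloxy)phenyl]prop-2-enoate | COC(=O)/C(=C/c1ccc(OCc2ccccc2)cc1)c1cc(C=O)ccc1OCc1ccccc1 | intermediate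
8 | 1-[2,4-bis(benzyloxy)-6-hydroxyphenyl]ethanone | CC(=O)c1c(O)cc(OCc2ccccc2)cc1OCc1ccccc1 | starting material
9 | methyl (E)-2-{2-(benzyloxy)-5-[(E)-3-(2,4-bis(benzyloxy)-6-hydroxyphenyl)-3-oxoprop-1-enyl]phenyl}-3-[4-(benzyloxy)phenyl]prop-2-enoate | COC(=O)/C(=C/c1ccc(OCc2ccccc2)cc1)c1cc(/C=C/C(=O)c2c(O)cc(OCc3ccccc3)cc2OCc2ccccc2)ccc1OCc1ccccc1 | intermediate (not isolated)
10 | (E)-2-{2-(benzyloxy)-5-[(E)-3-(2,4-bis(benzyloxy)-6-hydroxyphenyl)-3-oxoprop-1-enyl]phenyl}-3-[4-(benzyloxy)phenyl]prop-2-enoic acid | OC(=O)/C(=C/c1ccc(OCc2ccccc2)cc1)c1cc(/C=C/C(=O)c2c(O)cc(OCc3ccccc3)cc2OCc2ccccc2)ccc1OCc1ccccc1 | intermediate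
11 | (E)-2-{2-(benzyloxy)-5-[5,7-bis(benzyloxy)-4-oxo-4H-chromen-2-yl]phenyl}-3-[4-(benzyloxy)phenyl]prop-2-enoic acid | OC(=O)/C(=C/c1ccc(OCc2ccccc2)cc1)c1cc(-c2cc(=O)c3c(OCc4ccccc4)cc(OCc4ccccc4)cc3o2)ccc1OCc1ccccc1 | intermediate
12 | 3,5-bis(benzyloxy)phenol | Oc1cc(OCc2ccccc2)cc(OCc2ccccc2)c1 | starting material
13 | 3,5-bis(benzyloxy)-2-iodophenol | Oc1cc(OCc2ccccc2)cc(OCc2ccccc2)c1I | intermediate
14 | 3,5-bis(benzyloxy)-2-iodophenyl (E)-2-{2-(benzyloxy)-5-[5,7-bis(benzyloxy)-4-oxo-4H-chromen-2-yl]phenyl}-3-[4-(benzyloxy)phenyl]prop-2-enoate | O=C(Oc1cc(OCc2ccccc2)cc(OCc2ccccc2)c1I)/C(=C/c1ccc(OCc2ccccc2)cc1)c1cc(-c2cc(=O)c3c(OCc4ccccc4)cc(OCc4ccccc4)cc3o2)ccc1OCc1ccccc1 | intermediate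
15 | arylmagnesium chloride from 14 (MgCl in place of iodine) | O=C(Oc1cc(OCc2ccccc2)cc(OCc2ccccc2)c1[Mg]Cl)/C(=C/c1ccc(OCc2ccccc2)cc1)c1cc(-c2cc(=O)c3c(OCc4ccccc4)cc(OCc4ccccc4)cc3o2)ccc1OCc1ccccc1 | intermediate (not isolated)
16 | chloromagnesium phenoxide of (E)-1-[2,4-bis(benzyloxy)-6-hydroxyphenyl]-2-{2-(benzyloxy)-5-[5,7-bis(benzyloxy)-4-oxo-4H-chromen-2-yl]phenyl}-3-[4-(benzyloxy)phenyl]prop-2-en-1-one | O=C(c1c(O[Mg]Cl)cc(OCc2ccccc2)cc1OCc1ccccc1)/C(=C/c1ccc(OCc2ccccc2)cc1)c1cc(-c2cc(=O)c3c(OCc4ccccc4)cc(OCc4ccccc4)cc3o2)ccc1OCc1ccccc1 | intermediate (not isolated)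
17 | (2RS,3SR)-5,7-bis(benzyloxy)-2-[4-(benzyloxy)phenyl]-3-{2-(benzyloxy)-5-[5,7-bis(benzyloxy)-4-oxo-4H-chromen-2-yl]phenyl}-2,3-dihydro-4H-chromen-4-one (racemate, 2,3-trans; the 2R,3S enantiomer is drawn) | O=C1c2c(OCc3ccccc3)cc(OCc3ccccc3)cc2O[C@@H](c2ccc(OCc3ccccc3)cc2)[C@@H]1c1cc(-c2cc(=O)c3c(OCc4ccccc4)cc(OCc4ccccc4)cc3o2)ccc1OCc1ccccc1 | intermediate
18 | (2R,3R,4S)-5,7-bis(benzyloxy)-2-[4-(benzyloxy)phenyl]-3-{2-(benzyloxy)-5-[5,7-bis(benzyloxy)-4-oxo-4H-chromen-2-yl]phenyl}-3,4-dihydro-2H-chromen-4-ol | O[C@@H]1c2c(OCc3ccccc3)cc(OCc3ccccc3)cc2O[C@@H](c2ccc(OCc3ccccc3)cc2)[C@@H]1c1cc(-c2cc(=O)c3c(OCc4ccccc4)cc(OCc4ccccc4)cc3o2)ccc1OCc1ccccc1 | intermediate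
19 | (2R,3S)-5,7-bis(benzyloxy)-2-[4-(benzyloxy)phenyl]-3-{2-(benzyloxy)-5-[5,7-bis(benzyloxy)-4-oxo-4H-chromen-2-yl]phenyl}-2,3-dihydro-4H-chromen-4-one | O=C1c2c(OCc3ccccc3)cc(OCc3ccccc3)cc2O[C@@H](c2ccc(OCc3ccccc3)cc2)[C@@H]1c1cc(-c2cc(=O)c3c(OCc4ccccc4)cc(OCc4ccccc4)cc3o2)ccc1OCc1ccccc1 | intermediate
20 | (2R,3S)-5,7-dihydroxy-3-[2-hydroxy-5-(5,7-dihydroxy-4-oxo-4H-chromen-2-yl)phenyl]-2-(4-hydroxyphenyl)-2,3-dihydro-4H-chromen-4-one | O=C1c2c(O)cc(O)cc2O[C@@H](c2ccc(O)cc2)[C@@H]1c1cc(-c2cc(=O)c3c(O)cc(O)cc3o2)ccc1O | target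

**Step count and risks**

Total step count: 10. Longest linear sequence: 9 steps (1 → 4 → 7 → 10 → 11 → 14 → 17 → 18 → 19 → 20; steps 1, 2, 3, 4, 6, 7, 8, 9, 10).

The three steps most likely to fail:

Step 7 (Proposed new method). What may go wrong: addition of the exchange reagent to the flavone or enoate carbonyl before iodine–magnesium exchange, protonation of the arylmagnesium before the acyl shift, or stalling at the magnesium-chelated chalcone. The fallback uses known chemistry, insertion of an aryne into the carboxylic acid followed by oxa-Michael closure. It sets out from 13 and 11, so step 6 is not needed. Compound 13 is silylated (HMDS, THF, 70 °C) to [3,5-bis(benzyloxy)-2-iodophenoxy]trimethylsilane F1. Treatment with n-BuLi (THF, −78 °C; iodine–lithium exchange and O-to-C silyl shift) and then Tf2O gives 3,5-bis(benzyloxy)-2-(trimethylsilyl)phenyl trifluoromethanesulfonate F2. F2 and acid 11 with CsF in THF at 125 °C (sealed tube) should give 17: the carboxylate adds to the aryne carbon remote from the neighbouring benzyloxy group, the aryl anion takes the acyl group from oxygen, and the phenoxide closes by oxa-Michael addition. The route is rejoined at 17.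

Step 8. What may go wrong: hydride transfer that is too slow at a carbonyl flanked by the 5-benzyloxy group and the C3 aryl group, competing reduction of the flavone, or ring opening too slow for a full dynamic resolution. The fallback is a physical separation in place of asymmetric catalysis. It sets out from 17: preparative chiral HPLC on an amylose tris(3,5-dimethylphenylcarbamate) phase should deliver 19 directly, so the route is rejoined at 19 and step 9 is not needed. The other enantiomer can be returned to racemic 17 with catalytic DBU and separated again. No new compound arises (F0).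

Step 10. What may go wrong: over-reduction (hydrogenolysis of the benzylic C2–O1 bond, reduction of the C4 carbonyl or of the flavone C2=C3 bond) or incomplete removal of the hindered 5-O-benzyl groups. The fallback is a Lewis-acid debenzylation in place of hydrogenolysis. It sets out from 19: BCl3 with pentamethylbenzene as cation scavenger in CH2Cl2 at −78 °C, quenched cold with MeOH, should give 20 directly, so the route is rejoined at 20. No new compound arises (F0).

Further compounds
F1 | step 7 | [3,5-bis(benzyloxy)-2-iodophenoxy]trimethylsilane | C[Si](C)(C)Oc1cc(OCc2ccccc2)cc(OCc2ccccc2)c1I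
F2 | step 7 | 3,5-bis(benzyloxy)-2-(trimethylsilyl)phenyl trifluoromethanesulfonate | C[Si](C)(C)c1c(OS(=O)(=O)C(F)(F)F)cc(OCc2ccccc2)cc1OCc1ccccc1
F0 | step 8 | none | none
F0 | step 10 | none | none
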